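**Plan**
- Retrosynthesis: the C2 methylene of the oxolane is taken back to a lactone C=O; the C3–CH2Ar bond is cut (enolate benzylation); O1 is excised from between C2 and C5 (retro-Baeyer–Villiger), joining C2 to C5 to leave 3-(3,4-dimethoxybenzyl)cyclobutanone; its two ring bonds to the ketene carbons are cut to dichloroketene and methyleugenol.
- Enabling feature: in the oxolane ring, O1 lies between two CH2 groups (C2, C5) and the benzyl-bearing C4 is 1,3 to C2. With C2 at the carbonyl level, removal of O1 leaves a four-membered carbocycle with a mirror plane through C=O and the benzyl-bearing carbon, so its two ring CH2 groups are enantiotopic.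
- Forward order: [2+2] builds the cyclobutanone, oxygen insertion enlarges it to the five-membered oxacycle, the second arylmethyl arm is attached, and the carbonyl is reduced to CH2 with the ring kept closed.
- Stereochemistry: C4 (S) comes from catalyst-controlled choice between the enantiotopic migrating CH2 groups; C3 (S) comes from substrate control, the electrophile entering anti to the C4 substituent (trans).

Key step: step 3

Assumption: the target is the trans, C2-symmetric (3S,4S)-3,4-bis(3,4-dimethoxybenzyl)oxolane. The sense of induction of the chiral ligand in step 3 for a 3-benzyl substituent is not assumed; the ligand antipode that gives the (S)-lactone 8 is to be fixed by a small preliminary test.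

**Route**

Step 1
Reactants: 1 methyleugenol (4-allyl-1,2-dimethoxybenzene); 2 trichloroacetyl chloride
Product: 4 rac-2,2-dichloro-3-(3,4-dimethoxybenzyl)cyclobutan-1-one, via dichloroketene 3 (not isolated)
Conditions: activated Zn dust (2 equiv), 2 (1.5 equiv, slow addition), Et2O/DME, ultrasound, 15–20 °C
Reagents that add atoms: none
Why: Zinc reduces 2 to dichloroketene, which should add to the terminal alkene of 1 in a thermal ketene–alkene [2+2] cycloaddition with the ketene carbonyl carbon bonding to the terminal CH2, so the CCl2 group ends next to the benzyl-bearing carbon (racemic stereocenter, of no consequence).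

Step 2
Reactants: 4 rac-2,2-dichloro-3-(3,4-dimethoxybenzyl)cyclobutan-1-one
Product: 6 3-(3,4-dimethoxybenzyl)cyclobutan-1-one, via monochloro ketone 5 (not isolated)
Conditions: Zn dust (4 equiv), AcOH, 25 to 60 °C
Reagents that add atoms: none
Why: Reductive dehalogenation of an α,α-dichloro ketone by zinc in acetic acid should remove both chlorines through zinc enolates and leave the achiral, mirror-symmetric cyclobutanone.

Step 3
Reactants: 6 3-(3,4-dimethoxybenzyl)cyclobutan-1-one
Product: 8 (S)-4-(3,4-dimethoxybenzyl)oxolan-2-one, via Criegee adduct 7 (not isolated)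
Conditions: Sc(OTf)3 (5 mol%), chiral C2-symmetric N,N'-dioxide ligand (6 mol%; trimethylene-bridged bis-pipecolic 2,6-diisopropylanilide bis-N-oxide, antipode chosen for the S product), m-CPBA (1.2 equiv), EtOAc, −20 °C
Reagents that add atoms: m-CPBA (3-chloroperoxybenzoic acid), OOC(=O)c1cccc(Cl)c1
Why: The scandium triflate/N,N'-dioxide complex binds the ketone of 6, m-CPBA adds to the carbonyl carbon to give the Criegee adduct 7, and the one enantiotopic ring CH2 that the chiral pocket holds antiperiplanar to the O–O bond migrates from carbon to oxygen with loss of 3-chlorobenzoate, inserting the oxygen and enlarging the four-membered carbocycle to the five-membered lactone. The closest known reaction type is the catalytic enantioselective Baeyer–Villiger desymmetrization of 3-substituted cyclobutanones with chiral Lewis acid/peracid systems. No ring is closed by a cyclization; the oxolanone arises only by 1,2-shift ring expansion (four to five ring atoms), driven by release of cyclobutanone strain. The single new stereocenter, C4 of the lactone (the former prochiral C3 of 6), is set by catalyst control, that is, by which of the two C(=O)–CH2 bonds migrates. Regioselectivity is not an issue because both candidates are constitutionally identical CH2 groups, so the step needs enantiotopic-group selectivity and chemoselectivity; the latter should be secured by the far higher reactivity of the strained ketone than of the dimethoxyarene towards the peracid at −20 °C.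

Step 4
Reactants: 8 (S)-4-(3,4-dimethoxybenzyl)oxolan-2-one; 9 3,4-dimethoxybenzyl bromide (4-(bromomethyl)-1,2-dimethoxybenzene)
Product: 11 (3S,4S)-3,4-bis(3,4-dimethoxybenzyl)oxolan-2-one, via lithium enolate 10 (not isolated)
Conditions: LiN(SiMe3)2 (1.05 equiv), THF, −78 °C; then 9 (1.1 equiv), DMPU, −78 to −40 °C
Reagents that add atoms: none
Why: SN2 alkylation of the lithium enolate of a β-substituted γ-butyrolactone should take place on the face anti to the C4 arylmethyl group, which sets the new C3 stereocenter trans (3S) by substrate control.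

Step 5
Reactants: 11 (3S,4S)-3,4-bis(3,4-dimethoxybenzyl)oxolan-2-one
Product: 13 (3S,4S)-3,4-bis(3,4-dimethoxybenzyl)oxolan-2-ol (mixture of C2 epimers), via aluminium lactolate 12 (not isolated)
Conditions: i-Bu2AlH (1.1 equiv), CH2Cl2, −78 °C; aq. Rochelle salt (KNaC4H4O6) work-up
Reagents that add atoms: none
Why: Partial reduction of a lactone: at −78 °C one hydride adds and the tetrahedral aluminium alkoxide 12 should persist until work-up, so reduction stops at the lactol with the ring closed and C3/C4 untouched.

Step 6
Reactants: 13 (3S,4S)-3,4-bis(3,4-dimethoxybenzyl)oxolan-2-ol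
Product: 15 (3S,4S)-3,4-bis(3,4-dimethoxybenzyl)oxolane (target), via oxocarbenium ion 14 (not isolated)
Conditions: Et3SiH (3 equiv), Me3SiOTf (0.2 equiv), CH2Cl2, −78 °C
Reagents that add atoms: none
Why: Ionic hydrogenation of a lactol: the silyl triflate ionises C2–OH to the cyclic oxocarbenium ion 14, which excess silane should trap by hydride transfer faster than the aryl rings can attack at −78 °C; no stereocenter is formed or touched.

**Compound list**
1 | methyleugenol (4-allyl-1,2-dimethoxybenzene) | C=CCc1ccc(OC)c(OC)c1 | starting material
2 | trichloroacetyl chloride | O=C(Cl)C(Cl)(Cl)Cl | starting material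
3 | dichloroketene (formed in the flask) | O=C=C(Cl)Cl | intermediate
4 | rac-2,2-dichloro-3-(3,4-dimethoxybenzyl)cyclobutan-1-one | COc1ccc(CC2CC(=O)C2(Cl)Cl)cc1OC | intermediate
5 | 2-chloro-3-(3,4-dimethoxybenzyl)cyclobutan-1-one (diastereomer mixture, formed in the flask) | COc1ccc(CC2CC(=O)C2Cl)cc1OC | intermediate
6 | 3-(3,4-dimethoxybenzyl)cyclobutan-1-one | COc1ccc(CC2CC(=O)C2)cc1OC | intermediate
7 | Criegee adduct, 1-hydroxy-3-(3,4-dimethoxybenzyl)cyclobutyl 3-chloroperoxybenzoate (formed in the flask) | COc1ccc(CC2CC(O)(OOC(=O)c3cccc(Cl)c3)C2)cc1OC | intermediate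
8 | (S)-4-(3,4-dimethoxybenzyl)oxolan-2-one | COc1ccc(C[C@@H]2COC(=O)C2)cc1OC | intermediate
9 | 3,4-dimethoxybenzyl bromide (4-(bromomethyl)-1,2-dimethoxybenzene) | COc1ccc(CBr)cc1OC | starting material
10 | lithium (S)-4-(3,4-dimethoxybenzyl)-4,5-dihydrofuran-2-olate (enolate of 8, formed in the flask) | COc1ccc(C[C@@H]2COC([O-])=C2)cc1OC.[Li+] | intermediate
11 | (3S,4S)-3,4-bis(3,4-dimethoxybenzyl)oxolan-2-one | COc1ccc(C[C@@H]2C(=O)OC[C@H]2Cc2ccc(OC)c(OC)c2)cc1OC | intermediate
12 | diisobutylaluminium alkoxide of lactol 13 (formed in the flask) | COc1ccc(C[C@@H]2C(O[Al](CC(C)C)CC(C)C)OC[C@H]2Cc2ccc(OC)c(OC)c2)cc1OC | intermediate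
13 | (3S,4S)-3,4-bis(3,4-dimethoxybenzyl)oxolan-2-ol (C2 epimers) | COc1ccc(C[C@@H]2C(O)OC[C@H]2Cc2ccc(OC)c(OC)c2)cc1OC | intermediate
14 | (3S,4S)-3,4-bis(3,4-dimethoxybenzyl)-3,4-dihydro-2H-furan-1-ium triflate (oxocarbenium ion, formed in the flask) | COc1ccc(C[C@@H]2C=[O+]C[C@H]2Cc2ccc(OC)c(OC)c2)cc1OC.[O-]S(=O)(=O)C(F)(F)F | intermediate
15 | (3S,4S)-3,4-bis(3,4-dimethoxybenzyl)oxolane | COc1ccc(C[C@@H]2COC[C@H]2Cc2ccc(OC)c(OC)c2)cc1OC | target

**Step count**
Total steps: 6. Longest linear sequence: 6 steps (from 1).

**Steps most likely to fail**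

1. Step 3. The two enantiotopic CH2 groups may be poorly discriminated, because the benzyl group that breaks the symmetry is flexible and one carbon removed from the ring; uncatalysed background oxidation by the peracid would erode the selectivity further. Fallback: the oxidation is replaced by an enantiotopic deprotonation followed by oxidative cleavage. Setting out from 6, a homochiral lithium amide LiN[CH(Me)Ph]2 (antipode chosen for the S series) with Me3SiCl present in THF at −100 °C should give the silyl enol ether (S)-{[3-(3,4-dimethoxybenzyl)cyclobut-1-en-1-yl]oxy}trimethylsilane F1. Ozonolysis of its electron-rich enol double bond at −78 °C (stopped at the indicator end point to spare the arene) with NaBH4 work-up should give (S)-4-(3,4-dimethoxyphenyl)-3-(hydroxymethyl)butanoic acid F2. On acidification F2 lactonises and the route is rejoined at 8.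

2. Step 6. The oxocarbenium ion may be captured by one of the electron-rich aryl rings (intramolecular Friedel–Crafts alkylation), or may lose a proton to the enol ether with scrambling of C3, before hydride transfer. Fallback: the cation is avoided altogether. Setting out from 13, NaBH4 in MeOH should reduce the open hydroxy-aldehyde form to (2S,3S)-2,3-bis(3,4-dimethoxybenzyl)butane-1,4-diol F3. TsCl (1.05 equiv) in pyridine should then form (2S,3S)-2,3-bis(3,4-dimethoxybenzyl)-4-hydroxybutyl 4-methylbenzenesulfonate F4, which closes by 5-exo-tet displacement on warming and rejoins the route at 15.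

3. Step 4. Proton exchange between product and enolate may lead to double alkylation and incomplete conversion, and the labile electron-rich benzylic bromide may decompose. Fallback: the C–C bond is made by aldol addition instead of SN2 alkylation. Setting out from 8, the enolate 10 is treated with commercial 3,4-dimethoxybenzaldehyde at −78 °C to give (3R,4S)-4-(3,4-dimethoxybenzyl)-3-[(3,4-dimethoxyphenyl)(hydroxy)methyl]oxolan-2-one F5 (carbinol epimers, ring substituents trans). Hydrogenolysis of the benzylic C–OH bond (H2, Pd/C, AcOH, cat. HClO4) should then rejoin the route at 11.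

**Further compounds**
F1 | step 3 | (S)-{[3-(3,4-dimethoxybenzyl)cyclobut-1-en-1-yl]oxy}trimethylsilane | COc1ccc(C[C@@H]2C=C(O[Si](C)(C)C)C2)cc1OC
F2 | step 3 | (S)-4-(3,4-dimethoxyphenyl)-3-(hydroxymethyl)butanoic acid | COc1ccc(C[C@@H](CC(=O)O)CO)cc1OC
F3 | step 6 | (2S,3S)-2,3-bis(3,4-dimethoxybenzyl)butane-1,4-diol | COc1ccc(C[C@@H]([C@@H](CO)Cc2ccc(OC)c(OC)c2)CO)cc1OC
F4 | step 6 | (2S,3S)-2,3-bis(3,4-dimethoxybenzyl)-4-hydroxybutyl 4-methylbenzenesulfonate | COc1ccc(C[C@@H]([C@@H](CO)Cc2ccc(OC)c(OC)c2)COS(=O)(=O)c2ccc(C)cc2)cc1OC
F5 | step 4 | (3R,4S)-4-(3,4-dimethoxybenzyl)-3-[(3,4-dimethoxyphenyl)(hydroxy)methyl]oxolan-2-one (carbinol epimers) | COc1ccc(C(O)[C@@H]2C(=O)OC[C@H]2Cc2ccc(OC)c(OC)c2)cc1OC
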